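**Plan**

- Numbering used: C1 is the acyl-bearing bridgehead, C5 the prenyl-bearing bridgehead, C9 the bridging carbonyl. The retrosynthesis first removes an O-methyl helper, then cuts both bonds that tie the C6–C7–C8 bridge to ring A (C5–C6 and C1–C8). This deletes ring B and leaves a flat, achiral aromatic acylphloroglucinol (C21) and a racemic C10 cyclic sulfate that already carries the C7 prenyl group and the gem-dimethyl carbon.
- Enabling feature: ring A (C1, C2, C3, C4, C5, C9) is a masked phloroglucinol. Its C5 and C1 are 1,3-related carbon nucleophiles across C9 (a phenoxide carbon and, after dearomatisation, a β-triketone carbon). The C10 piece has a primary SN2 end (C6) and a tertiary SN1 end (C8).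
- Forward: ring A is bought as phloroglucinol and dressed by C-acylation, 4-O-methylation and two C-prenylations. The C10 piece comes from ethyl 3-hydroxy-3-methylbutanoate by dianion prenylation, reduction and cyclic sulfate formation. One flask then joins the two and closes ring B, and demethylation ends the route.
- Stereochemistry: C5 from a chiral bis-ammonium ion pair in the alkylation; C1 from C5 through the three-atom tether; C7 from a Curtin–Hammett funnel of the racemic centre (cation epimerisation, chair closure with equatorial prenyl). The 4-O-methyl group directs closure to C1 and is removed last.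

Key step: step 7

Remark: the target is drawn as its 4-hydroxy-2-oxo enol tautomer; the free β-diketone is expected to equilibrate with the 2-hydroxy-4-oxo form.
Remark: the cinchona-derived dication in step 7 is defined as the pseudo-enantiomer that favours the 5R adduct.

**Route**

Step 1
Reactants: 1 phloroglucinol; 2 isobutyryl chloride
Product: 3 phlorisobutyrophenone, 2-methyl-1-(2,4,6-trihydroxyphenyl)propan-1-one
Conditions: AlCl3 (3.5 equiv), PhNO2/CH2Cl2, 0 °C to 60 °C; aq. HCl
Reagents that add atoms: none
Why: Friedel–Crafts C-acylation of the electron-rich triol; the aluminium chelate of the product ketone is deactivated, so a single acyl group should enter.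

Step 2
Reactants: 3 phlorisobutyrophenone
Product: 4 1-(2,6-dihydroxy-4-methoxyphenyl)-2-methylpropan-1-one
Conditions: Me2SO4 (1.0 equiv), K2CO3 (1.05 equiv), acetone, reflux
Reagents that add atoms: dimethyl sulfate, COS(=O)(=O)OC
Why: Williamson O-methylation; the 4-hydroxyl group is the only one not chelated to the ketone and the most acidic, so it should be methylated selectively.

Step 3
Reactants: 4 1-(2,6-dihydroxy-4-methoxyphenyl)-2-methylpropan-1-one; 5 prenyl bromide
Product: 6 1-[2,6-dihydroxy-4-methoxy-3,5-bis(3-methylbut-2-en-1-yl)phenyl]-2-methylpropan-1-one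
Conditions: 5 (2.3 equiv), KOH (10 % in H2O), 0 °C to rt
Reagents that add atoms: none
Why: C-alkylation of the acylphloroglucinol dianion in water, where the hydrogen-bonded phenoxide oxygens are masked, at the two free ring carbons ortho and para to the phenoxides; this is the classical double C-prenylation of acylphloroglucinols.

Step 4
Reactants: 7 ethyl 3-hydroxy-3-methylbutanoate; 5 prenyl bromide
Product: 8 ethyl (±)-3-hydroxy-3-methyl-2-(3-methylbut-2-en-1-yl)butanoate
Conditions: LiN(iPr)2 (2.2 equiv), THF, −78 °C to −20 °C; then 5; aq. NH4Cl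
Reagents that add atoms: none
Why: Fráter–Seebach alkylation of the alkoxide–enolate dianion of a β-hydroxy ester at the α-carbon; the dianion cannot undergo retro-aldol cleavage, and the new centre (the later C7) is deliberately left racemic.

Step 5
Reactants: 8 ethyl (±)-3-hydroxy-3-methyl-2-(3-methylbut-2-en-1-yl)butanoate
Product: 9 (±)-3-methyl-2-(3-methylbut-2-en-1-yl)butane-1,3-diol
Conditions: LiAlH4, Et2O, 0 °C; Fieser work-up
Reagents that add atoms: none
Why: hydride reduction of the ester to the primary alcohol; the isolated trisubstituted alkene and the tertiary alcohol are inert.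

Step 6
Reactants: 9 (±)-3-methyl-2-(3-methylbut-2-en-1-yl)butane-1,3-diol
Product: 10 (±)-4,4-dimethyl-5-(3-methylbut-2-en-1-yl)-1,3,2-dioxathiane 2,2-dioxide
Conditions: 1,1'-sulfonyldiimidazole (1.2 equiv), NaH (2.2 equiv), THF, −20 °C to 0 °C; aq. NH4Cl
Reagents that add atoms: 1,1'-sulfonyldiimidazole, O=S(=O)(n1ccnc1)n1ccnc1
Why: sulfonyl transfer to the primary alkoxide and six-membered ring closure at sulfur by the tertiary alkoxide give the cyclic sulfate directly at the sulfate oxidation level, so no oxidant meets the prenyl alkene.

Step 7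
Reactants: 6 1-[2,6-dihydroxy-4-methoxy-3,5-bis(3-methylbut-2-en-1-yl)phenyl]-2-methylpropan-1-one; 10 (±)-4,4-dimethyl-5-(3-methylbut-2-en-1-yl)-1,3,2-dioxathiane 2,2-dioxide
Product: 13 (1R,5R,7S)-4-methoxy-8,8-dimethyl-1-(2-methylpropanoyl)-3,5,7-tris(3-methylbut-2-en-1-yl)bicyclo[3.3.1]non-3-ene-2,9-dione, via dicesium enolate sulfate 11 (not isolated), via bis(trimethylsilyl) derivative 12 (not isolated)
Conditions: 10 (1.5 equiv), 2,7-bis[(O(9)-allylhydrocinchoninium-N-yl)methyl]naphthalene dibromide or its hydrocinchonidinium pseudo-enantiomer (20 mol %, whichever delivers the drawn configuration), CsOH·H2O (4 equiv), 4 Å molecular sieves, toluene/CH2Cl2, −40 °C; then in the same flask 2,6-di-tert-butyl-4-methylpyridine, Me3SiOTf (excess), −78 °C to −30 °C; aq. NaHCO3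
Reagents that add atoms: none
Why: Proposed new method: the dianion of 6, held in a contact ion pair by the chiral bis-ammonium dication, should open cyclic sulfate 10 at its primary carbon through a prenyl-bearing ring carbon (SN2, C-alkylative dearomatisation, C5–C6) to give 11, and after silylation to 12 the tertiary silyl sulfate should ionise so that the C8 cation is captured by C1 of the silyl enol ether (SN1, C1–C8) with loss of bis(trimethylsilyl) sulfate. The closest known reaction types are the enantioselective alkylative dearomatisation of 2-acyl-4,6-diprenylphloroglucinols by a Michael acceptor under the same class of cinchona bis-ammonium phase-transfer catalysts, the double C-alkylation of stabilised carbanions by cyclic sulfates, and the Lewis-acid-induced tert-alkylation of silyl enol ethers, which as a Me3SiOTf-triggered cation–enol ether cyclisation has closed this same bond in related bicyclo[3.3.1]nonane triones. Ring B (C1, C9, C5, C6, C7, C8) is the only ring closed, in a 6-(enolexo)-exo-tet mode through a chair transition state. C5 is set by the catalyst, which covers one face of the planar dianion, C1 follows from C5 because the three-atom tether reaches only the same face, and C7 is set under Curtin–Hammett control: the two C7 epimers of the cation should interconvert by a reversible 1,2-hydride shift between C7 and C8, and only the epimer with the C7 prenyl group equatorial (exo) in the chair should close fast, which is why 10 is used as the racemate. The step needs C- over O-alkylation and C5 over C1 in the first event, secured by the chelated, flanked phenoxide oxygens and by the acyl group that lowers the nucleophilicity of C1. In the second event it needs C1 over C3, over oxygen and over the three prenyl alkenes, secured by the 4-O-methyl group (attack by C3 gives an O-methyl oxocarbenium ion that cannot lose its methyl group and reverts), by reversible O-alkylation under Me3SiOTf, and by ionising a leaving group under aprotic buffered conditions instead of protonating an alkene.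

Step 8
Reactants: 13 (1R,5R,7S)-4-methoxy-8,8-dimethyl-1-(2-methylpropanoyl)-3,5,7-tris(3-methylbut-2-en-1-yl)bicyclo[3.3.1]non-3-ene-2,9-dione
Product: 14 (1R,5R,7S)-4-hydroxy-8,8-dimethyl-1-(2-methylpropanoyl)-3,5,7-tris(3-methylbut-2-en-1-yl)bicyclo[3.3.1]non-3-ene-2,9-dione
Conditions: LiCl (10 equiv), DMSO, 120 °C; aq. HCl
Reagents that add atoms: none
Why: SN2 dealkylation of the vinylogous methyl ester by chloride in a dipolar aprotic solvent (Krapcho-type demethylation), the usual unmasking of the enolised 1,3-diketone in this class; C1 and C5 are quaternary bridgeheads and C7–H is not activated, so no stereocentre should be touched.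

**Compound list**

1 | phloroglucinol (benzene-1,3,5-triol) | Oc1cc(O)cc(O)c1 | starting material
2 | isobutyryl chloride (2-methylpropanoyl chloride) | CC(C)C(Cl)=O | starting material
3 | phlorisobutyrophenone, 2-methyl-1-(2,4,6-trihydroxyphenyl)propan-1-one | CC(C)C(=O)c1c(O)cc(O)cc1O | intermediate
4 | 1-(2,6-dihydroxy-4-methoxyphenyl)-2-methylpropan-1-one | CC(C)C(=O)c1c(O)cc(OC)cc1O | intermediate
5 | prenyl bromide (1-bromo-3-methylbut-2-ene) | CC(C)=CCBr | starting material
6 | 1-[2,6-dihydroxy-4-methoxy-3,5-bis(3-methylbut-2-en-1-yl)phenyl]-2-methylpropan-1-one | CC(C)C(=O)c1c(O)c(CC=C(C)C)c(OC)c(CC=C(C)C)c1O | intermediate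
7 | ethyl 3-hydroxy-3-methylbutanoate | CCOC(=O)CC(C)(C)O | starting material
8 | ethyl (±)-3-hydroxy-3-methyl-2-(3-methylbut-2-en-1-yl)butanoate | CCOC(=O)C(CC=C(C)C)C(C)(C)O | intermediate
9 | (±)-3-methyl-2-(3-methylbut-2-en-1-yl)butane-1,3-diol | OCC(CC=C(C)C)C(C)(C)O | intermediate
10 | (±)-4,4-dimethyl-5-(3-methylbut-2-en-1-yl)-1,3,2-dioxathiane 2,2-dioxide (cyclic sulfate of 9) | CC(C)=CCC1COS(=O)(=O)OC1(C)C | intermediate
11 | dicesium salt of (6R)-3-hydroxy-5-methoxy-2-(2-methylpropanoyl)-4,6-bis(3-methylbut-2-en-1-yl)-6-[3-methyl-2-(3-methylbut-2-en-1-yl)-3-(sulfooxy)butyl]cyclohexa-2,4-dien-1-one (enolate and sulfate monoester; both epimers at the side-chain carbon that becomes C7) | [Cs+].[Cs+].CC(C)=CCC1=C(OC)[C@@](CC=C(C)C)(CC(CC=C(C)C)C(C)(C)OS(=O)(=O)[O-])C(=O)C(C(=O)C(C)C)=C1[O-] | intermediate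
12 | bis(trimethylsilyl) derivative of 11: silyl enol ether at the 3-oxygen and trimethylsilyl sulfate at the tertiary carbon (6R; both side-chain epimers) | CC(C)=CCC1=C(OC)[C@@](CC=C(C)C)(CC(CC=C(C)C)C(C)(C)OS(=O)(=O)O[Si](C)(C)C)C(=O)C(C(=O)C(C)C)=C1O[Si](C)(C)C | intermediate
13 | (1R,5R,7S)-4-methoxy-8,8-dimethyl-1-(2-methylpropanoyl)-3,5,7-tris(3-methylbut-2-en-1-yl)bicyclo[3.3.1]non-3-ene-2,9-dione | CC(C)=CCC1=C(OC)[C@@]2(CC=C(C)C)C[C@H](CC=C(C)C)C(C)(C)[C@@](C(=O)C(C)C)(C1=O)C2=O | intermediate
14 | (1R,5R,7S)-4-hydroxy-8,8-dimethyl-1-(2-methylpropanoyl)-3,5,7-tris(3-methylbut-2-en-1-yl)bicyclo[3.3.1]non-3-ene-2,9-dione | CC(C)=CCC1=C(O)[C@@]2(CC=C(C)C)C[C@H](CC=C(C)C)C(C)(C)[C@@](C(=O)C(C)C)(C1=O)C2=O | target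

**Count and risks**

Total step count: 8. Longest linear sequence: 5 steps (steps 1, 2, 3, 7, 8; the branch through steps 4, 5, 6, 7, 8 is equally long).

Steps most likely to fail:

1. Step 7. What may go wrong: the ion pair may give poor face selection, or the hard, β-branched electrophile may alkylate oxygen. The hydride-shift equilibration at C7 may be incomplete, so that the mismatched epimer closes slowly to the 7-endo isomer. The cation may be lost to elimination, to irreversible O-capture or to attack by the C5 prenyl alkene.
Fallback (known chemistry only), setting out from 9 and 6 and coming back at 13: diol 9 is resolved by preparative chromatography on a chiral stationary phase to (S)-3-methyl-2-(3-methylbut-2-en-1-yl)butane-1,3-diol F1. Its primary hydroxyl group alone is triflated (Tf2O, 2,6-di-tert-butylpyridine, CH2Cl2, −78 °C) to (S)-3-hydroxy-3-methyl-2-(3-methylbut-2-en-1-yl)butyl trifluoromethanesulfonate F2. The dilithium dianion of 6 (LiN(SiMe3)2, THF, −78 °C to 0 °C) is C-alkylated by F2 in the established alkylative dearomatisation with primary triflates. The enantiopure side chain makes the two C5 epimers diastereomers, and the (6R)-configured tertiary alcohol (6R)-3-hydroxy-6-[(2S)-3-hydroxy-3-methyl-2-(3-methylbut-2-en-1-yl)butyl]-5-methoxy-2-(2-methylpropanoyl)-4,6-bis(3-methylbut-2-en-1-yl)cyclohexa-2,4-dien-1-one F3 is separated from its 6S epimer by chromatography. Irradiation of F3 (LED near 390 nm, degassed CH2Cl2) should then close C1–C8 by the known photocyclisation of dearomatised acylphloroglucinol tertiary alcohols, in which excited-state intramolecular proton transfer in the chelated enol ionises the alcohol, and should give 13.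

2. Step 3. What may go wrong: the sequence may stall at mono-prenylation, or drift to O-alkylation and to over-alkylated, dearomatised tri-prenyl products.
Fallback, setting out from 3 and coming back at 6: the order of events at ring A is changed. The free triol 3 is C-prenylated twice (5, aq. KOH, 0 °C; the classical procedure on the more nucleophilic trianion) to deoxycohumulone F6. The single non-chelated 4-hydroxyl group of F6 is then methylated (Me2SO4 1 equiv, K2CO3, acetone) to give 6.

3. Step 4. What may go wrong: the mono-alkoxide may cleave by retro-aldol reaction before the enolate forms, or the dianion may be alkylated at oxygen or twice.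
Fallback, setting out from 5 and coming back at 9: the tertiary hydroxyl group is introduced after the carbon skeleton instead. The lithium dienolate of commercial ethyl 3-methylbut-2-enoate (LiN(iPr)2, THF/DMPU, −78 °C) is alkylated by 5 at the α-carbon with deconjugation to ethyl (±)-5-methyl-2-(prop-1-en-2-yl)hex-4-enoate F4. LiAlH4 reduction gives (±)-lavandulol F5. Mukaiyama hydration (Co(acac)2 cat., PhSiH3, O2, THF, rt) of the 1,1-disubstituted alkene, which should react faster than the trisubstituted one, gives 9.

Further compounds
F1 | step 7 | (S)-3-methyl-2-(3-methylbut-2-en-1-yl)butane-1,3-diol | OC[C@H](CC=C(C)C)C(C)(C)O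
F2 | step 7 | (S)-3-hydroxy-3-methyl-2-(3-methylbut-2-en-1-yl)butyl trifluoromethanesulfonate | CC(C)=CC[C@@H](COS(=O)(=O)C(F)(F)F)C(C)(C)O
F3 | step 7 | (6R)-3-hydroxy-6-[(2S)-3-hydroxy-3-methyl-2-(3-methylbut-2-en-1-yl)butyl]-5-methoxy-2-(2-methylpropanoyl)-4,6-bis(3-methylbut-2-en-1-yl)cyclohexa-2,4-dien-1-one | CC(C)=CCC1=C(OC)[C@@](CC=C(C)C)(C[C@H](CC=C(C)C)C(C)(C)O)C(=O)C(C(=O)C(C)C)=C1O
F4 | step 4 | ethyl (±)-5-methyl-2-(prop-1-en-2-yl)hex-4-enoate | CCOC(=O)C(CC=C(C)C)C(C)=C
F5 | step 4 | (±)-lavandulol, (±)-5-methyl-2-(prop-1-en-2-yl)hex-4-en-1-ol | OCC(CC=C(C)C)C(C)=C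
F6 | step 3 | deoxycohumulone, 2-methyl-1-[2,4,6-trihydroxy-3,5-bis(3-methylbut-2-en-1-yl)phenyl]propan-1-one | CC(C)C(=O)c1c(O)c(CC=C(C)C)c(O)c(CC=C(C)C)c1O
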